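The route rests on reading C2 of the pyran ring, the quaternary carbon held between O1 and the cis C3=C4 double bond, as the former carbonyl carbon of a coumarin. In one operation a hard methyl nucleophile adds twice to that lactone and mild acid recloses O1–C2. Both C2–CH3 bonds and the 2,2-dimethyl-2H-pyran therefore arise together, and the alkene geometry is inherited. The precursor is a 5-methoxy-7-(methoxymethoxy)coumarin bearing a (4-methoxyphenyl)ethynyl group at C6. This diarylalkyne ignores organometallics and is oxidised to the 1,2-diketone only afterwards. C6 is addressed earlier by formylation directed from the free 5-OH.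

Key step: step 6

Remark on the chemistry: the target has no stereocentre, and its only geometric element is the cis ring alkene C3=C4; the o-hydroxybenzil is treated as the open, hydrogen-bonded diketone drawn in the target structure, although it can equilibrate with its cyclic hemiketal.

Step 1
Reactants: 1 5,7-dihydroxy-2H-chromen-2-one (5,7-dihydroxycoumarin)
Product: 2 5-hydroxy-7-(methoxymethoxy)-2H-chromen-2-one
Conditions: MOMCl (1.0 equiv), K2CO3 (1.1 equiv), acetone, 0 °C → rt
Reagents that add atoms: chloromethyl methyl ether (MOMCl), COCCl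
Why: Williamson-type O-alkylation with a limiting charge of MOMCl should fall on the 7-OH, which is the more acidic phenol (its anion is conjugated with the lactone carbonyl in a para-quinone-methide sense) and lacks the peri contact with C4–H that hinders the 5-OH, while the minor 5-O and bis ethers are separable and can be hydrolysed back to 1.

Step 2
Reactants: 2 5-hydroxy-7-(methoxymethoxy)-2H-chromen-2-one
Product: 4 5-hydroxy-7-(methoxymethoxy)-2-oxo-2H-chromene-6-carbaldehyde, via 6-hydroxymethyl phenol 3 (not isolated)
Conditions: MgCl2 (anhydrous, 3 equiv), Et3N (4 equiv), (CH2O)n (8 equiv), THF, reflux; cold aq citric acid work-up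
Reagents that add atoms: paraformaldehyde (reacts as formaldehyde), C=O
Why: Casnati–Skattebøl ortho-formylation: the magnesium 5-phenoxide binds formaldehyde and passes it through a cyclic transition state to its only free ortho carbon C6 (the other ortho position is the ring-fusion carbon C4a), and the resulting benzylic alkoxide of 3 hands hydride to a second formaldehyde, so that C8 is not touched and the MOM acetal and lactone survive the weakly basic medium.

Step 3
Reactants: 4 5-hydroxy-7-(methoxymethoxy)-2-oxo-2H-chromene-6-carbaldehyde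
Product: 5 5-methoxy-7-(methoxymethoxy)-2-oxo-2H-chromene-6-carbaldehyde
Conditions: MeI (2 equiv), K2CO3 (2 equiv), DMF, rt → 40 °C
Reagents that add atoms: iodomethane, CI
Why: Williamson O-methylation of the chelated, aldehyde-flanked 5-phenoxide in a dipolar aprotic solvent, under which the aldehyde, lactone and MOM acetal are inert.

Step 4
Reactants: 5 5-methoxy-7-(methoxymethoxy)-2-oxo-2H-chromene-6-carbaldehyde
Product: 6 6-ethynyl-5-methoxy-7-(methoxymethoxy)-2H-chromen-2-one
Conditions: dimethyl (1-diazo-2-oxopropyl)phosphonate (1.3 equiv), K2CO3 (2 equiv), MeOH/THF, 0 °C → rt; aq NH4Cl work-up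
Reagents that add atoms: dimethyl (1-diazo-2-oxopropyl)phosphonate, COP(=O)(OC)C(=[N+]=[N-])C(C)=O
Why: Ohira–Bestmann variant of the Seyferth–Gilbert homologation: methoxide deacetylates the reagent, the diazophosphonate anion olefinates the non-enolisable aldehyde and loss of N2 with 1,2-hydride shift gives the terminal alkyne, while any reversible methanolysis of the lactone is undone on the mildly acidic work-up because the cis geometry is kept.

Step 5
Reactants: 6 6-ethynyl-5-methoxy-7-(methoxymethoxy)-2H-chromen-2-one; 7 4-iodoanisole
Product: 8 5-methoxy-7-(methoxymethoxy)-6-[(4-methoxyphenyl)ethynyl]-2H-chromen-2-one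
Conditions: PdCl2(PPh3)2 (3 mol %), CuI (5 mol %), Et3N/THF (degassed), 50 °C
Reagents that add atoms: 4-iodoanisole (7), COc1ccc(I)cc1
Why: Sonogashira coupling: oxidative addition of the aryl iodide to zerovalent palladium and transfer of the copper acetylide take place at the terminal alkyne carbon, remote from the two ortho alkoxy groups, and amine base at mild temperature leaves lactone and MOM untouched.

Step 6
Reactants: 8 5-methoxy-7-(methoxymethoxy)-6-[(4-methoxyphenyl)ethynyl]-2H-chromen-2-one; 9 methylmagnesium bromide
Product: 12 5-methoxy-7-(methoxymethoxy)-6-[(4-methoxyphenyl)ethynyl]-2,2-dimethyl-2H-chromene, via ring-opened Z-enone phenol 10 (not isolated), via Z-allylic diol 11 (not isolated)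
Conditions: CeCl3 (anhydrous, 5 equiv), MeMgBr (5 equiv), THF, −78 → 0 °C; water/aq NH4Cl quench; crude in CH2Cl2, PPTS (10 mol %), rt
Reagents that add atoms: methylmagnesium bromide (9), C[Mg]Br
Why: The organocerium reagent attacks the lactone carbonyl C2, the tetrahedral alkoxide collapses with release of the O1 phenoxide to the cis aryl enone 10, and a second 1,2-addition gives the tertiary allylic alkoxide of 11; after a near-neutral quench, catalytic PPTS ionises this doubly activated tertiary allylic alcohol (or dehydrates it to the o-quinone methide) and O1 closes on C2. The closest known reaction type is the classical twofold addition of methyl Grignard or methyllithium reagents to coumarins followed by acid cyclisation of the cis-hydroxyallyl phenol to a 2,2-dimethyl-2H-chromene. The single ring formed, the six-membered pyran, closes by 6-endo capture of the allyl cation terminus by the phenol oxygen, equivalent to an oxa-6π electrocyclisation of the quinone methide, and only O1 can do this because the other oxygen flanking C4a (O5) is methylated. No stereocentre is created, and the Z geometry of C3=C4 passes unchanged from the lactone ring, which keeps O1 within reach of C2. The selectivity needed is 1,2- over 1,4-addition together with complete double addition: the peri 5-OMe shields C4, the 5- and 7-oxygen donors lower its electrophilicity, and the oxophilic, weakly basic cerium reagent suppresses both conjugate addition and enolisation of the methyl ketone. The diarylalkyne, the aryl ethers and the MOM acetal are inert to the reagent, and separating the quench from the PPTS closure keeps the MOM group in place.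

Step 7
Reactants: 12 5-methoxy-7-(methoxymethoxy)-6-[(4-methoxyphenyl)ethynyl]-2,2-dimethyl-2H-chromene
Product: 13 1-[5-methoxy-7-(methoxymethoxy)-2,2-dimethyl-2H-chromen-6-yl]-2-(4-methoxyphenyl)ethane-1,2-dione
Conditions: PdCl2 (10 mol %), DMSO (dry, N2), 120–140 °C
Reagents that add atoms: dimethyl sulfoxide, CS(C)=O
Why: Alkyne-to-1,2-diketone oxidation catalysed by divalent palladium with DMSO as oxygen donor, a reagent pair known to oxidise diaryl C≡C bonds in preference to C=C bonds, so the hindered pyran alkene should persist; the MOM group is deliberately still in place because a free 7-OH beside the activated alkyne would close to a 2-arylbenzofuran.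

Step 8
Reactants: 13 1-[5-methoxy-7-(methoxymethoxy)-2,2-dimethyl-2H-chromen-6-yl]-2-(4-methoxyphenyl)ethane-1,2-dione
Product: 14 1-(7-hydroxy-5-methoxy-2,2-dimethyl-2H-chromen-6-yl)-2-(4-methoxyphenyl)ethane-1,2-dione (target)
Conditions: 3 M aq HCl, THF, 40 °C
Reagents that add atoms: none
Why: Acid hydrolysis of the aryl MOM acetal, eased by the ortho carbonyl that hydrogen-bonds the released phenol, in aqueous rather than alcoholic medium so that the diketone is not ketalised, under which the methyl ethers and the 2,2-dimethylpyran alkene are stable.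

Compound list
1 | 5,7-dihydroxy-2H-chromen-2-one | O=C1C=Cc2c(O)cc(O)cc2O1 | starting material
2 | 5-hydroxy-7-(methoxymethoxy)-2H-chromen-2-one | COCOc1cc(O)c2C=CC(=O)Oc2c1 | intermediate
3 | 5-hydroxy-6-(hydroxymethyl)-7-(methoxymethoxy)-2H-chromen-2-one | COCOc1cc2OC(=O)C=Cc2c(O)c1CO | intermediate (not isolated)
4 | 5-hydroxy-7-(methoxymethoxy)-2-oxo-2H-chromene-6-carbaldehyde | COCOc1cc2OC(=O)C=Cc2c(O)c1C=O | intermediate
5 | 5-methoxy-7-(methoxymethoxy)-2-oxo-2H-chromene-6-carbaldehyde | COCOc1cc2OC(=O)C=Cc2c(OC)c1C=O | intermediate
6 | 6-ethynyl-5-methoxy-7-(methoxymethoxy)-2H-chromen-2-one | COCOc1cc2OC(=O)C=Cc2c(OC)c1C#C | intermediate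
7 | 4-iodoanisole | COc1ccc(I)cc1 | starting material
8 | 5-methoxy-7-(methoxymethoxy)-6-[(4-methoxyphenyl)ethynyl]-2H-chromen-2-one | COCOc1cc2OC(=O)C=Cc2c(OC)c1C#Cc1ccc(OC)cc1 | intermediate
9 | methylmagnesium bromide | C[Mg]Br | starting material
10 | (3Z)-4-{2-hydroxy-6-methoxy-4-(methoxymethoxy)-5-[(4-methoxyphenyl)ethynyl]phenyl}but-3-en-2-one | COCOc1cc(O)c(/C=C\C(C)=O)c(OC)c1C#Cc1ccc(OC)cc1 | intermediate (not isolated)
11 | 2-[(1Z)-3-hydroxy-3-methylbut-1-en-1-yl]-3-methoxy-5-(methoxymethoxy)-4-[(4-methoxyphenyl)ethynyl]phenol | COCOc1cc(O)c(/C=C\C(C)(C)O)c(OC)c1C#Cc1ccc(OC)cc1 | intermediate (not isolated)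
12 | 5-methoxy-7-(methoxymethoxy)-6-[(4-methoxyphenyl)ethynyl]-2,2-dimethyl-2H-chromene | COCOc1cc2OC(C)(C)C=Cc2c(OC)c1C#Cc1ccc(OC)cc1 | intermediate
13 | 1-[5-methoxy-7-(methoxymethoxy)-2,2-dimethyl-2H-chromen-6-yl]-2-(4-methoxyphenyl)ethane-1,2-dione | COCOc1cc2OC(C)(C)C=Cc2c(OC)c1C(=O)C(=O)c1ccc(OC)cc1 | intermediate
14 | 1-(7-hydroxy-5-methoxy-2,2-dimethyl-2H-chromen-6-yl)-2-(4-methoxyphenyl)ethane-1,2-dione | COc1ccc(C(=O)C(=O)c2c(O)cc3c(c2OC)C=CC(C)(C)O3)cc1 | target

Total step count: 8. Longest linear sequence: 8 steps (1 → 14); 7 and 9 are purchased.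

Steps most likely to fail

Step 6.
- What may go wrong: methyl may be delivered to C4 instead of C2. The reaction may also stop after the first methyl, because the ring-opened ketone is enolised or hides as its cyclic hemiketal alkoxide, which then ionises to a chromenylium ion on acidification. Loss of the MOM group during reclosure is a lesser concern.
- Fallback, from 8 back to 11: the lactone is no longer the electrophile. Methanolysis of 8 with NaOMe in MeOH, solvent exchange to DMF and silylation of the released phenoxide with TBSCl would give methyl (2Z)-3-{2-[(tert-butyldimethylsilyl)oxy]-6-methoxy-4-(methoxymethoxy)-5-[(4-methoxyphenyl)ethynyl]phenyl}prop-2-enoate F1.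
- With O1 blocked the ketone stage cannot cyclise, and the two ortho substituents screen the β-carbon. MeLi in THF at −78 °C should then convert this plain cinnamate ester into (3Z)-4-{2-[(tert-butyldimethylsilyl)oxy]-6-methoxy-4-(methoxymethoxy)-5-[(4-methoxyphenyl)ethynyl]phenyl}-2-methylbut-3-en-2-ol F2.
- TBAF buffered with AcOH frees the phenol to give 11, which closes to 12 with PPTS as in the main route.

Step 7.
- What may go wrong: the flanking acetal oxygen may take part in the palladium-activated alkyne (5-endo closure with loss of the MOM group). The MOM group may be lost thermally or through trace acid at the oxidation temperature, or the pyran alkene may be attacked.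
- Fallback, from 12 back to 13: electrophilic activation of the alkyne is avoided altogether. Copper-catalysed syn-hydroboration (CuCl, Xantphos, NaOt-Bu, B2pin2, MeOH, THF, rt) should place boron at the less hindered alkyne carbon next to the anisyl ring. This gives 2-[(Z)-2-[5-methoxy-7-(methoxymethoxy)-2,2-dimethyl-2H-chromen-6-yl]-1-(4-methoxyphenyl)ethenyl]-4,4,5,5-tetramethyl-1,3,2-dioxaborolane F3. The orientation has no bearing on the outcome, since the benzylic CH2 is oxidised next.
- NaBO3·4H2O in THF/water converts the C–B bond into the ketone 2-[5-methoxy-7-(methoxymethoxy)-2,2-dimethyl-2H-chromen-6-yl]-1-(4-methoxyphenyl)ethan-1-one F4.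
- Base-catalysed aerobic α-oxidation of this deoxybenzoin (DABCO, air, DMF, 90 °C) delivers 13.

Step 1.
- What may go wrong: discrimination between the two phenols may be insufficient, and over-alkylation may occur.
- Fallback, from 1 back to 2: selection by alkylation rate is replaced by selection through leaving-group ability in acyl cleavage. Ac2O/pyridine gives 2-oxo-2H-chromene-5,7-diyl diacetate F5.
- Thiolysis with PhSH and imidazole in NMP should remove the acetate of the more acidic, less hindered 7-phenol to give 7-hydroxy-2-oxo-2H-chromen-5-yl acetate F6.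
- MOMCl and i-Pr2NEt in CH2Cl2 then give 7-(methoxymethoxy)-2-oxo-2H-chromen-5-yl acetate F7.
- Brief K2CO3/MeOH at 0 °C releases the 5-OH to give 2.

Further compounds
F1 | step 6 | methyl (2Z)-3-{2-[(tert-butyldimethylsilyl)oxy]-6-methoxy-4-(methoxymethoxy)-5-[(4-methoxyphenyl)ethynyl]phenyl}prop-2-enoate | COCOc1cc(O[Si](C)(C)C(C)(C)C)c(/C=C\C(=O)OC)c(OC)c1C#Cc1ccc(OC)cc1
F2 | step 6 | (3Z)-4-{2-[(tert-butyldimethylsilyl)oxy]-6-methoxy-4-(methoxymethoxy)-5-[(4-methoxyphenyl)ethynyl]phenyl}-2-methylbut-3-en-2-ol | COCOc1cc(O[Si](C)(C)C(C)(C)C)c(/C=C\C(C)(C)O)c(OC)c1C#Cc1ccc(OC)cc1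
F3 | step 7 | 2-[(Z)-2-[5-methoxy-7-(methoxymethoxy)-2,2-dimethyl-2H-chromen-6-yl]-1-(4-methoxyphenyl)ethenyl]-4,4,5,5-tetramethyl-1,3,2-dioxaborolane | COCOc1cc2OC(C)(C)C=Cc2c(OC)c1/C=C(\c1ccc(OC)cc1)B1OC(C)(C)C(C)(C)O1
F4 | step 7 | 2-[5-methoxy-7-(methoxymethoxy)-2,2-dimethyl-2H-chromen-6-yl]-1-(4-methoxyphenyl)ethan-1-one | COCOc1cc2OC(C)(C)C=Cc2c(OC)c1CC(=O)c1ccc(OC)cc1
F5 | step 1 | 2-oxo-2H-chromene-5,7-diyl diacetate | CC(=O)Oc1cc(OC(C)=O)c2C=CC(=O)Oc2c1
F6 | step 1 | 7-hydroxy-2-oxo-2H-chromen-5-yl acetate | CC(=O)Oc1cc(O)cc2OC(=O)C=Cc12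
F7 | step 1 | 7-(methoxymethoxy)-2-oxo-2H-chromen-5-yl acetate | CC(=O)Oc1cc(OCOC)cc2OC(=O)C=Cc12
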